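The route rests on disconnecting rings A and B of the labdane-type decalin at C4–C5 and C9–C10 together with the C8–O bond. An (E,E)-configured epoxy-farnesylacetone, oxidised at its trans terminal methyl (future C18) and epoxidised at C3–C4, is folded chair–chair by a Lewis acid: both carbocycles and a dihydropyran close in one operation, setting C4, C5, C10, C9 and the equatorial C8 oxygen relative to the C3 epoxide carbon. The feature exploited is the trans-decalin with equatorial C18 on C4, C20 on C10, the equatorial C9 chain and the C8 tertiary oxygen. Redox adjustment at C3, C6 and C18, then attachment and peroxidation of a six-carbon unit, complete the target.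

Key step: step 4

Remark: the target is taken as drawn, with the γ-lactone trans-fused to the 1,2-dioxane; labdane numbering is used for the decalin (C18 = 4α ester carbon, C16 = CH3/CH2 carbon on C13) and 1′–6′ for the six-carbon unit on C13 (C1′ peroxide CH, C3′ lactone CH–O, C4′ methyl-bearing peroxide carbon, C6′ lactone carbonyl), so the target is (1′R,3′S,4′R).
Remark: the (2S,3S)-epoxide 4 and tricycle 5 were checked against the target (3β-OH, 4α-CH2O, 5α-H, 10β-CH3, 9α-H, 8α-O) and need no structural change; the ketone is carried unprotected so that the epoxide never meets a deprotection acid, and the dioxane is closed by an exo displacement.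

Step 1
Reactants: 1 (5E,9E)-farnesylacetone
Product: 2 (5E,9E,13E)-15-hydroxy-6,10,14-trimethylpentadeca-5,9,13-trien-2-one
Conditions: SeO2 (cat.), t-BuOOH, salicylic acid (cat.), CH2Cl2, 0 °C to rt, stopped at partial conversion
Reagents that add atoms: tert-butyl hydroperoxide CC(C)(C)OO
Why: SeO2-catalysed allylic oxidation (ene reaction then [2,3]-sigmatropic shift) should attack the terminal, most accessible trisubstituted alkene at its (E)-methyl group, while the methyl ketone is inert at room temperature.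

Step 2
Reactants: 2 (5E,9E,13E)-15-hydroxy-6,10,14-trimethylpentadeca-5,9,13-trien-2-one
Product: 3 (5E,9E)-12-[(2S,3S)-3-(hydroxymethyl)-3-methyloxiran-2-yl]-6,10-dimethyldodeca-5,9-dien-2-one
Conditions: Ti(OiPr)4 (cat.), L-(+)-diethyl tartrate, t-BuOOH, 4 Å MS, CH2Cl2, −20 °C
Reagents that add atoms: tert-butyl hydroperoxide CC(C)(C)OO
Why: Sharpless asymmetric epoxidation of the (E)-allylic alcohol with L-(+)-tartrate should give the (2S,3S)-epoxy alcohol (future C3 and C4) under reagent control, the remote alkenes and the ketone not binding the titanium–tartrate catalyst.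

Step 3
Reactants: 3 (5E,9E)-12-[(2S,3S)-3-(hydroxymethyl)-3-methyloxiran-2-yl]-6,10-dimethyldodeca-5,9-dien-2-one
Product: 4 (5E,9E)-12-[(2S,3S)-3-(tert-butyldiphenylsilyloxymethyl)-3-methyloxiran-2-yl]-6,10-dimethyldodeca-5,9-dien-2-one
Conditions: TBDPSCl, imidazole, CH2Cl2, rt
Reagents that add atoms: tert-butyldiphenylsilyl chloride CC(C)(C)[Si](Cl)(c1ccccc1)c1ccccc1
Why: Imidazole-mediated silylation of the primary alcohol gives a bulky, weakly Lewis-basic ether that should not chelate aluminium and should survive the cyclisation.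

Step 4
Reactants: 4 (5E,9E)-12-[(2S,3S)-3-(tert-butyldiphenylsilyloxymethyl)-3-methyloxiran-2-yl]-6,10-dimethyldodeca-5,9-dien-2-one
Product: 5 18-(tert-butyldiphenylsilyloxy)-8α,13-epoxy-14,15-dinorlabd-12-en-3β-ol
Conditions: MeAlCl2 (2.2 equiv), CH2Cl2, −78 °C; Et3N/MeOH quench, aq. NaHCO3
Reagents that add atoms: none
Why: MeAlCl2 activates the epoxide, the C5=C10 alkene attacks the tertiary epoxide carbon C4 opposite to the C4–O bond (ring A, 6-endo), the C8=C9 alkene adds to C10 (ring B, 6-endo-trig) and the tether ketone oxygen captures the tertiary C8 cation (six-membered ring through oxygen), the oxocarbenium ion then losing H12 to give the enol ether. The closest known reaction type is the Lewis acid-promoted epoxy-polyene cyclisation with oxygen termination, together with the acid-induced closure of farnesylacetone to the same tricyclic enol ether skeleton. C4 is set by stereospecific inversion of the epoxide, so the CH2OSi group trans to the chain becomes the equatorial 4α substituent (C18) and the cis methyl the axial C19. C5/C10 and C9/C8 follow from anti addition across the two (E)-alkenes in a chair–chair fold, which places H5 and H9 axial (α), C20 axial (β) and the C8 oxygen equatorial (α). The step needs facial selectivity over the whole cascade, and this is secured by the (3S) epoxide carbon, whose C3–O bond must lie equatorial in the chair transition state of ring A. Two equivalents of Lewis acid are used because the ketone also binds aluminium, and the low temperature limits proton loss from the intermediate cations.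

Step 5
Reactants: 5 18-(tert-butyldiphenylsilyloxy)-8α,13-epoxy-14,15-dinorlabd-12-en-3β-ol
Product: 7 O-[18-(tert-butyldiphenylsilyloxy)-8α,13-epoxy-14,15-dinorlabd-12-en-3β-yl] S-methyl dithiocarbonate, via sodium xanthate 6 (not isolated)
Conditions: NaH, CS2, THF, 0 °C to rt; then MeI
Reagents that add atoms: carbon disulfide S=C=S; iodomethane CI
Why: Xanthate formation (first half of the Barton–McCombie sequence) should proceed by addition of the secondary C3 alkoxide to CS2 and S-methylation, the enol ether and silyl ether being stable to base.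

Step 6
Reactants: 7 O-[18-(tert-butyldiphenylsilyloxy)-8α,13-epoxy-14,15-dinorlabd-12-en-3β-yl] S-methyl dithiocarbonate
Product: 8 18-(tert-butyldiphenylsilyloxy)-8α,13-epoxy-14,15-dinorlabd-12-ene
Conditions: Bu3SnH, AIBN, toluene, 110 °C
Reagents that add atoms: none
Why: Barton–McCombie deoxygenation: stannyl radical addition to C=S and β-scission give the secondary C3 radical, which is reduced by the tin hydride without creating a stereocentre and out of reach of the enol ether alkene.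

Step 7
Reactants: 8 18-(tert-butyldiphenylsilyloxy)-8α,13-epoxy-14,15-dinorlabd-12-ene
Product: 10 8α,18-dihydroxy-14,15-dinorlabdan-13-one, via enol ether alcohol 9 (not isolated)
Conditions: TBAF, THF, rt; then 1 M HCl, rt
Reagents that add atoms: water O
Why: Fluoride desilylation followed by acid hydrolysis of the cyclic enol ether (C12 protonation, hydration, hemiketal opening) should give the open 8α-hydroxy methyl ketone without touching a stereocentre.

Step 8
Reactants: 10 8α,18-dihydroxy-14,15-dinorlabdan-13-one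
Product: 12 8α-hydroxy-13-oxo-14,15-dinorlabdan-18-oic acid, via C18 aldehyde 11 (not isolated)
Conditions: TEMPO (cat.), NaClO2, NaOCl (cat.), MeCN/phosphate buffer (pH 6.7), 35 °C
Reagents that add atoms: sodium chlorite [Na+].[O-]Cl=O
Why: Oxoammonium/chlorite oxidation converts only the primary C18 alcohol, through its aldehyde, into the acid, since the tertiary C8 alcohol and the ketone cannot be oxidised under these conditions.

Step 9
Reactants: 12 8α-hydroxy-13-oxo-14,15-dinorlabdan-18-oic acid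
Product: 13 8α-hydroxy-13-oxo-14,15-dinorlabdan-18,6α-olide
Conditions: [Fe(PDP)(MeCN)2](SbF6)2 (3 × 5 mol%; ligand enantiomer chosen to match acid 12), H2O2 (3 × 1.2 equiv), MeCN, rt
Reagents that add atoms: hydrogen peroxide OO
Why: Carboxylate-directed C–H lactonisation with a non-haem iron/H2O2 catalyst: the bound C18 carboxylate should hold the iron-oxo unit next to the equatorial H6α, the only γ-hydrogen within reach (C2 is anti to C18), and oxygen is delivered with retention to close the five-membered 18,6α-lactone and fix C6.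

Step 10
Reactants: 13 8α-hydroxy-13-oxo-14,15-dinorlabdan-18,6α-olide
Product: 15 methyl 6α,8α-dihydroxy-13-oxo-14,15-dinorlabdan-18-oate, via potassium carboxylate 14 (not isolated)
Conditions: KOH, MeOH/H2O, 65 °C; CO2 to pH 8, evaporate; then MeI, DMF, rt
Reagents that add atoms: potassium hydroxide [K+].[OH-]; iodomethane CI
Why: Saponification of the γ-lactone and O-alkylation of the carboxylate with MeI under bicarbonate buffering, which is too weak to form the C6 alkoxide, should give the hydroxy ester without relactonisation.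

Step 11
Reactants: 15 methyl 6α,8α-dihydroxy-13-oxo-14,15-dinorlabdan-18-oate
Product: 16 methyl 13-oxo-6α,8α-bis(triethylsilyloxy)-14,15-dinorlabdan-18-oate
Conditions: TESOTf, 2,6-lutidine, CH2Cl2, −78 to 0 °C
Reagents that add atoms: triethylsilyl trifluoromethanesulfonate CC[Si](CC)(CC)OS(=O)(=O)C(F)(F)F
Why: Silylation with a silyl triflate and a hindered pyridine base should cap the hindered secondary C6 and tertiary C8 hydroxyls, which blocks relactonisation and hemiketal formation in the following steps.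

Step 12
Reactants: 16 methyl 13-oxo-6α,8α-bis(triethylsilyloxy)-14,15-dinorlabdan-18-oate
Product: 18 methyl 6α,8α-bis(triethylsilyloxy)-13-(trifluoromethanesulfonyloxy)-14,15-dinorlabd-13(16)-en-18-oate, via potassium enolate 17 (not isolated)
Conditions: KN(SiMe3)2, THF, −78 °C; then PhNTf2
Reagents that add atoms: N-phenylbis(trifluoromethanesulfonimide) O=S(=O)(N(c1ccccc1)S(=O)(=O)C(F)(F)F)C(F)(F)F
Why: Kinetic deprotonation of the methyl ketone at the methyl group and O-sulfonylation of the enolate should give the 1,1-disubstituted enol triflate, the C18 ester having no α-hydrogen.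

Step 13
Reactants: 19 but-3-yn-1-ol
Product: 20 tert-butyl(but-3-yn-1-yloxy)diphenylsilane
Conditions: TBDPSCl, imidazole, CH2Cl2, rt
Reagents that add atoms: tert-butyldiphenylsilyl chloride CC(C)(C)[Si](Cl)(c1ccccc1)c1ccccc1
Why: Standard imidazole-mediated silylation of the primary alcohol.

Step 14
Reactants: 20 tert-butyl(but-3-yn-1-yloxy)diphenylsilane
Product: 23 (E)-6-(tert-butyldiphenylsilyloxy)-4-methylhex-3-en-1-ol, via alkenylalane 21 (not isolated), via lithium alanate 22 (not isolated)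
Conditions: Me3Al, Cp2ZrCl2 (cat.), CH2Cl2, 0 °C to rt; then n-BuLi, THF, −78 °C; ethylene oxide, −78 °C to rt
Reagents that add atoms: trimethylaluminium C[Al](C)C; ethylene oxide C1CO1
Why: Negishi zirconium-catalysed carboalumination adds CH3 and Al syn across the alkyne, and the alkenylalanate then opens ethylene oxide with retention of geometry, which should give the (E)-homoallylic alcohol with the new chain cis to the methyl group.

Step 15
Reactants: 23 (E)-6-(tert-butyldiphenylsilyloxy)-4-methylhex-3-en-1-ol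
Product: 24 (E)-6-(tert-butyldiphenylsilyloxy)-4-methylhex-3-enal
Conditions: Dess–Martin periodinane, NaHCO3, CH2Cl2, 0 °C; used crude at once
Reagents that add atoms: none
Why: Buffered Dess–Martin oxidation should give the β,γ-unsaturated aldehyde without moving the alkene into conjugation.

Step 16
Reactants: 18 methyl 6α,8α-bis(triethylsilyloxy)-13-(trifluoromethanesulfonyloxy)-14,15-dinorlabd-13(16)-en-18-oate; 24 (E)-6-(tert-butyldiphenylsilyloxy)-4-methylhex-3-enal
Product: 25 methyl 13-[(1′RS,3′E)-6′-(tert-butyldiphenylsilyloxy)-1′-hydroxy-4′-methylhex-3′-enyl]-6α,8α-bis(triethylsilyloxy)-14,15-dinorlabd-13(16)-en-18-oate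
Conditions: CrCl2 (excess), NiCl2 (cat.), DMF, rt
Reagents that add atoms: none
Why: Nozaki–Hiyama–Kishi coupling: the alkenylchromium species formed from the enol triflate under nickel catalysis adds chemoselectively to the aldehyde, forming C13–C1′; the uncontrolled C1′ carbinol is converged in the next two steps.

Step 17
Reactants: 25 methyl 13-[(1′RS,3′E)-6′-(tert-butyldiphenylsilyloxy)-1′-hydroxy-4′-methylhex-3′-enyl]-6α,8α-bis(triethylsilyloxy)-14,15-dinorlabd-13(16)-en-18-oate
Product: 26 methyl 13-[(3′E)-6′-(tert-butyldiphenylsilyloxy)-4′-methyl-1′-oxohex-3′-enyl]-6α,8α-bis(triethylsilyloxy)-14,15-dinorlabd-13(16)-en-18-oate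
Conditions: Dess–Martin periodinane, NaHCO3, CH2Cl2, 0 °C
Reagents that add atoms: none
Why: Dess–Martin oxidation of the allylic alcohol to the α-methylene ketone removes the uncontrolled C1′ centre under non-basic conditions that should not conjugate the skipped alkene.

Step 18
Reactants: 26 methyl 13-[(3′E)-6′-(tert-butyldiphenylsilyloxy)-4′-methyl-1′-oxohex-3′-enyl]-6α,8α-bis(triethylsilyloxy)-14,15-dinorlabd-13(16)-en-18-oate
Product: 27 methyl 13-[(1′S,3′E)-6′-(tert-butyldiphenylsilyloxy)-1′-hydroxy-4′-methylhex-3′-enyl]-6α,8α-bis(triethylsilyloxy)-14,15-dinorlabd-13(16)-en-18-oate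
Conditions: (R)-Me-CBS oxazaborolidine, catecholborane, toluene, −78 °C
Reagents that add atoms: none
Why: Corey–Bakshi–Shibata reduction: with the (R)-oxazaborolidine the 2-substituted vinyl group acts as the large substituent, so hydride should be delivered to give the (1′S)-allylic alcohol, and catecholborane at low temperature does not hydroborate the alkenes.

Step 19
Reactants: 27 methyl 13-[(1′S,3′E)-6′-(tert-butyldiphenylsilyloxy)-1′-hydroxy-4′-methylhex-3′-enyl]-6α,8α-bis(triethylsilyloxy)-14,15-dinorlabd-13(16)-en-18-oate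
Product: 28 methyl 13-[(1′S,3′S,4′S)-6′-(tert-butyldiphenylsilyloxy)-3′,4′-epoxy-1′-hydroxy-4′-methylhexyl]-6α,8α-bis(triethylsilyloxy)-14,15-dinorlabd-13(16)-en-18-oate
Conditions: L-fructose-derived Shi ketone (cat.), KHSO5 (Oxone), K2CO3, Bu4NHSO4, MeCN/dimethoxymethane/aq. buffer (pH 10.5), 0 °C
Reagents that add atoms: potassium peroxymonosulfate [K+].[O-]S(=O)(=O)OO
Why: Shi asymmetric epoxidation: the chiral dioxirane should epoxidise the electron-rich (E)-trisubstituted alkene through a spiro transition state to the (3′S,4′S)-epoxide under catalyst control, the 1,1-disubstituted alkene reacting much more slowly.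

Step 20
Reactants: 28 methyl 13-[(1′S,3′S,4′S)-6′-(tert-butyldiphenylsilyloxy)-3′,4′-epoxy-1′-hydroxy-4′-methylhexyl]-6α,8α-bis(triethylsilyloxy)-14,15-dinorlabd-13(16)-en-18-oate
Product: 29 methyl 13-[(1′S,3′S,4′S)-6′-(tert-butyldiphenylsilyloxy)-3′,4′-epoxy-1′-(methanesulfonyloxy)-4′-methylhexyl]-6α,8α-bis(triethylsilyloxy)-14,15-dinorlabd-13(16)-en-18-oate
Conditions: Ms2O, Et3N, CH2Cl2, −20 °C; cold work-up, used at once
Reagents that add atoms: methanesulfonic anhydride CS(=O)(=O)OS(C)(=O)=O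
Why: O-sulfonylation with retention at C1′ removes the hydroxyl that could open the epoxide and installs the leaving group, the anhydride avoiding chloride that could displace the allylic sulfonate.

Step 21
Reactants: 29 methyl 13-[(1′S,3′S,4′S)-6′-(tert-butyldiphenylsilyloxy)-3′,4′-epoxy-1′-(methanesulfonyloxy)-4′-methylhexyl]-6α,8α-bis(triethylsilyloxy)-14,15-dinorlabd-13(16)-en-18-oate
Product: 31 methyl 13-[(1′R,3′S,4′R)-6′-(tert-butyldiphenylsilyloxy)-1′,4′-epidioxy-3′-hydroxy-4′-methylhexyl]-6α,8α-bis(triethylsilyloxy)-14,15-dinorlabd-13(16)-en-18-oate, via hydroperoxy mesylate 30 (not isolated)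
Conditions: H2O2 (anhydrous, in Et2O), H3PMo12O40 (cat.), Et2O, 0 °C; aqueous wash; then Cs2CO3, MeCN, 0 °C
Reagents that add atoms: hydrogen peroxide OO
Why: Phosphomolybdic acid-catalysed perhydrolysis should open the trisubstituted epoxide at the tertiary C4′ with inversion, and the hydroperoxide anion then displaces the C1′ mesylate in a 6-exo-tet SN2 reaction with inversion to give the (1′R)-1,2-dioxane, the intramolecular mode excluding SN2′ attack at the terminal methylene.

Step 22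
Reactants: 31 methyl 13-[(1′R,3′S,4′R)-6′-(tert-butyldiphenylsilyloxy)-1′,4′-epidioxy-3′-hydroxy-4′-methylhexyl]-6α,8α-bis(triethylsilyloxy)-14,15-dinorlabd-13(16)-en-18-oate
Product: 32 methyl 13-[(1′R,3′S,4′R)-1′,4′-epidioxy-3′,6′-dihydroxy-4′-methylhexyl]-6α,8α-dihydroxy-14,15-dinorlabd-13(16)-en-18-oate
Conditions: HF·pyridine, pyridine/THF, 0 °C to rt
Reagents that add atoms: none
Why: Acidic fluoride should cleave both triethylsilyl ethers and the primary TBDPS ether while the dialkyl peroxide survives, no base being present that could trigger Kornblum–DeLaMare cleavage at C1′.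

Step 23
Reactants: 32 methyl 13-[(1′R,3′S,4′R)-1′,4′-epidioxy-3′,6′-dihydroxy-4′-methylhexyl]-6α,8α-dihydroxy-14,15-dinorlabd-13(16)-en-18-oate
Product: 35 CNP0162504.1 (methyl 6α,8α-dihydroxy-13-[(3R,4aS,7aR)-7a-methyl-6-oxohexahydrofuro[3,2-c][1,2]dioxin-3-yl]-14,15-dinorlabd-13(16)-en-18-oate), via hydroxy aldehyde 33 (not isolated), via lactol 34 (not isolated)
Conditions: TEMPO (cat.), PhI(OAc)2, CH2Cl2, rt
Reagents that add atoms: none
Why: TEMPO/PhI(OAc)2 oxidative lactonisation should oxidise only the primary C6′ alcohol to the aldehyde, which the C3′ hydroxyl (trans-diequatorial to the C5′ chain) traps as the lactol that is oxidised on to the trans-fused γ-lactone, the hindered C6 and tertiary C8 alcohols and the peroxide remaining untouched.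

Compound list
1 | (5E,9E)-farnesylacetone | CC(=O)CC/C=C(\C)CC/C=C(\C)CCC=C(C)C | starting material
2 | (5E,9E,13E)-15-hydroxy-6,10,14-trimethylpentadeca-5,9,13-trien-2-one | CC(=O)CC/C=C(\C)CC/C=C(\C)CC/C=C(\C)CO | intermediate
3 | (5E,9E)-12-[(2S,3S)-3-(hydroxymethyl)-3-methyloxiran-2-yl]-6,10-dimethyldodeca-5,9-dien-2-one | CC(=O)CC/C=C(\C)CC/C=C(\C)CC[C@@H]1O[C@@]1(C)CO | intermediate
4 | (5E,9E)-12-[(2S,3S)-3-(tert-butyldiphenylsilyloxymethyl)-3-methyloxiran-2-yl]-6,10-dimethyldodeca-5,9-dien-2-one (key-step precursor) | CC(=O)CC/C=C(\C)CC/C=C(\C)CC[C@@H]1O[C@@]1(C)CO[Si](c2ccccc2)(c2ccccc2)C(C)(C)C | intermediate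
5 | 18-(tert-butyldiphenylsilyloxy)-8α,13-epoxy-14,15-dinorlabd-12-en-3β-ol (key-step product) | CC1=CC[C@@H]2[C@@]3(C)CC[C@H](O)[C@@](C)(CO[Si](c4ccccc4)(c4ccccc4)C(C)(C)C)[C@@H]3CC[C@@]2(C)O1 | intermediate
6 | sodium xanthate of 5 (3β-O-dithiocarbonate sodium salt) | CC1=CC[C@@H]2[C@@]3(C)CC[C@H](OC(=S)[S-])[C@@](C)(CO[Si](c4ccccc4)(c4ccccc4)C(C)(C)C)[C@@H]3CC[C@@]2(C)O1.[Na+] | intermediate (not isolated)
7 | O-[18-(tert-butyldiphenylsilyloxy)-8α,13-epoxy-14,15-dinorlabd-12-en-3β-yl] S-methyl dithiocarbonate | CC1=CC[C@@H]2[C@@]3(C)CC[C@H](OC(=S)SC)[C@@](C)(CO[Si](c4ccccc4)(c4ccccc4)C(C)(C)C)[C@@H]3CC[C@@]2(C)O1 | intermediate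
8 | 18-(tert-butyldiphenylsilyloxy)-8α,13-epoxy-14,15-dinorlabd-12-ene | CC1=CC[C@@H]2[C@@]3(C)CCC[C@@](C)(CO[Si](c4ccccc4)(c4ccccc4)C(C)(C)C)[C@@H]3CC[C@@]2(C)O1 | intermediate
9 | 8α,13-epoxy-14,15-dinorlabd-12-en-18-ol | CC1=CC[C@@H]2[C@@]3(C)CCC[C@@](C)(CO)[C@@H]3CC[C@@]2(C)O1 | intermediate (not isolated)
10 | 8α,18-dihydroxy-14,15-dinorlabdan-13-one | CC(=O)CC[C@@H]1[C@@]2(C)CCC[C@@](C)(CO)[C@@H]2CC[C@@]1(C)O | intermediate
11 | 8α-hydroxy-13-oxo-14,15-dinorlabdan-18-al | CC(=O)CC[C@@H]1[C@@]2(C)CCC[C@@](C)(C=O)[C@@H]2CC[C@@]1(C)O | intermediate (not isolated)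
12 | 8α-hydroxy-13-oxo-14,15-dinorlabdan-18-oic acid | CC(=O)CC[C@@H]1[C@@]2(C)CCC[C@@](C)(C(=O)O)[C@@H]2CC[C@@]1(C)O | intermediate
13 | 8α-hydroxy-13-oxo-14,15-dinorlabdan-18,6α-olide | CC(=O)CC[C@@H]1[C@@]2(C)CCC[C@@](C)(C(=O)O3)[C@@H]2[C@@H]3C[C@@]1(C)O | intermediate
14 | potassium 6α,8α-dihydroxy-13-oxo-14,15-dinorlabdan-18-oate | CC(=O)CC[C@@H]1[C@@]2(C)CCC[C@@](C)(C(=O)[O-])[C@@H]2[C@@H](O)C[C@@]1(C)O.[K+] | intermediate (not isolated)
15 | methyl 6α,8α-dihydroxy-13-oxo-14,15-dinorlabdan-18-oate | CC(=O)CC[C@@H]1[C@@]2(C)CCC[C@@](C)(C(=O)OC)[C@@H]2[C@@H](O)C[C@@]1(C)O | intermediate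
16 | methyl 13-oxo-6α,8α-bis(triethylsilyloxy)-14,15-dinorlabdan-18-oate | CC(=O)CC[C@@H]1[C@@]2(C)CCC[C@@](C)(C(=O)OC)[C@@H]2[C@@H](O[Si](CC)(CC)CC)C[C@@]1(C)O[Si](CC)(CC)CC | intermediate
17 | potassium 13(16)-enolate of 16 | C=C([O-])CC[C@@H]1[C@@]2(C)CCC[C@@](C)(C(=O)OC)[C@@H]2[C@@H](O[Si](CC)(CC)CC)C[C@@]1(C)O[Si](CC)(CC)CC.[K+] | intermediate (not isolated)
18 | methyl 6α,8α-bis(triethylsilyloxy)-13-(trifluoromethanesulfonyloxy)-14,15-dinorlabd-13(16)-en-18-oate | C=C(OS(=O)(=O)C(F)(F)F)CC[C@@H]1[C@@]2(C)CCC[C@@](C)(C(=O)OC)[C@@H]2[C@@H](O[Si](CC)(CC)CC)C[C@@]1(C)O[Si](CC)(CC)CC | intermediate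
19 | but-3-yn-1-ol | C#CCCO | starting material
20 | tert-butyl(but-3-yn-1-yloxy)diphenylsilane | C#CCCO[Si](c1ccccc1)(c1ccccc1)C(C)(C)C | intermediate
21 | (E)-[4-(tert-butyldiphenylsilyloxy)-2-methylbut-1-enyl]dimethylalane | C[Al](C)/C=C(\C)CCO[Si](c1ccccc1)(c1ccccc1)C(C)(C)C | intermediate (not isolated)
22 | lithium butyl[(E)-4-(tert-butyldiphenylsilyloxy)-2-methylbut-1-enyl]dimethylalanate | [Li+].CCCC[Al-](C)(C)/C=C(\C)CCO[Si](c1ccccc1)(c1ccccc1)C(C)(C)C | intermediate (not isolated)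
23 | (E)-6-(tert-butyldiphenylsilyloxy)-4-methylhex-3-en-1-ol | OCC/C=C(\C)CCO[Si](c1ccccc1)(c1ccccc1)C(C)(C)C | intermediate
24 | (E)-6-(tert-butyldiphenylsilyloxy)-4-methylhex-3-enal | O=CC/C=C(\C)CCO[Si](c1ccccc1)(c1ccccc1)C(C)(C)C | intermediate
25 | methyl 13-[(1′RS,3′E)-6′-(tert-butyldiphenylsilyloxy)-1′-hydroxy-4′-methylhex-3′-enyl]-6α,8α-bis(triethylsilyloxy)-14,15-dinorlabd-13(16)-en-18-oate | C=C(CC[C@@H]1[C@@]2(C)CCC[C@@](C)(C(=O)OC)[C@@H]2[C@@H](O[Si](CC)(CC)CC)C[C@@]1(C)O[Si](CC)(CC)CC)C(O)C/C=C(\C)CCO[Si](c1ccccc1)(c1ccccc1)C(C)(C)C | intermediate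
26 | methyl 13-[(3′E)-6′-(tert-butyldiphenylsilyloxy)-4′-methyl-1′-oxohex-3′-enyl]-6α,8α-bis(triethylsilyloxy)-14,15-dinorlabd-13(16)-en-18-oate | C=C(CC[C@@H]1[C@@]2(C)CCC[C@@](C)(C(=O)OC)[C@@H]2[C@@H](O[Si](CC)(CC)CC)C[C@@]1(C)O[Si](CC)(CC)CC)C(=O)C/C=C(\C)CCO[Si](c1ccccc1)(c1ccccc1)C(C)(C)C | intermediate
27 | (1′S)-allylic alcohol: methyl 13-[(1′S,3′E)-6′-(tert-butyldiphenylsilyloxy)-1′-hydroxy-4′-methylhex-3′-enyl]-6α,8α-bis(triethylsilyloxy)-14,15-dinorlabd-13(16)-en-18-oate | C=C(CC[C@@H]1[C@@]2(C)CCC[C@@](C)(C(=O)OC)[C@@H]2[C@@H](O[Si](CC)(CC)CC)C[C@@]1(C)O[Si](CC)(CC)CC)[C@@H](O)C/C=C(\C)CCO[Si](c1ccccc1)(c1ccccc1)C(C)(C)C | intermediate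
28 | (1′S,3′S,4′S)-epoxy alcohol: methyl 13-[6′-(tert-butyldiphenylsilyloxy)-3′,4′-epoxy-1′-hydroxy-4′-methylhexyl]-6α,8α-bis(triethylsilyloxy)-14,15-dinorlabd-13(16)-en-18-oate | C=C(CC[C@@H]1[C@@]2(C)CCC[C@@](C)(C(=O)OC)[C@@H]2[C@@H](O[Si](CC)(CC)CC)C[C@@]1(C)O[Si](CC)(CC)CC)[C@@H](O)C[C@@H]1O[C@@]1(C)CCO[Si](c1ccccc1)(c1ccccc1)C(C)(C)C | intermediate
29 | (1′S,3′S,4′S)-epoxy mesylate (1′-methanesulfonate of 28) | C=C(CC[C@@H]1[C@@]2(C)CCC[C@@](C)(C(=O)OC)[C@@H]2[C@@H](O[Si](CC)(CC)CC)C[C@@]1(C)O[Si](CC)(CC)CC)[C@@H](OS(C)(=O)=O)C[C@@H]1O[C@@]1(C)CCO[Si](c1ccccc1)(c1ccccc1)C(C)(C)C | intermediate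
30 | (1′S,3′S,4′R)-4′-hydroperoxy-3′-hydroxy-1′-mesylate | C=C(CC[C@@H]1[C@@]2(C)CCC[C@@](C)(C(=O)OC)[C@@H]2[C@@H](O[Si](CC)(CC)CC)C[C@@]1(C)O[Si](CC)(CC)CC)[C@@H](OS(C)(=O)=O)C[C@H](O)[C@](C)(OO)CCO[Si](c1ccccc1)(c1ccccc1)C(C)(C)C | intermediate (not isolated)
31 | (1′R,3′S,4′R)-1,2-dioxane: methyl 13-[6′-(tert-butyldiphenylsilyloxy)-1′,4′-epidioxy-3′-hydroxy-4′-methylhexyl]-6α,8α-bis(triethylsilyloxy)-14,15-dinorlabd-13(16)-en-18-oate | C=C(CC[C@@H]1[C@@]2(C)CCC[C@@](C)(C(=O)OC)[C@@H]2[C@@H](O[Si](CC)(CC)CC)C[C@@]1(C)O[Si](CC)(CC)CC)[C@H]1C[C@H](O)[C@@](C)(CCO[Si](c2ccccc2)(c2ccccc2)C(C)(C)C)OO1 | intermediate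
32 | methyl 13-[(1′R,3′S,4′R)-1′,4′-epidioxy-3′,6′-dihydroxy-4′-methylhexyl]-6α,8α-dihydroxy-14,15-dinorlabd-13(16)-en-18-oate | C=C(CC[C@@H]1[C@@]2(C)CCC[C@@](C)(C(=O)OC)[C@@H]2[C@@H](O)C[C@@]1(C)O)[C@H]1C[C@H](O)[C@@](C)(CCO)OO1 | intermediate
33 | 6′-aldehyde of 32 (hydroxy aldehyde) | C=C(CC[C@@H]1[C@@]2(C)CCC[C@@](C)(C(=O)OC)[C@@H]2[C@@H](O)C[C@@]1(C)O)[C@H]1C[C@H](O)[C@@](C)(CC=O)OO1 | intermediate (not isolated)
34 | trans-fused lactol (anomeric mixture) | C=C(CC[C@@H]1[C@@]2(C)CCC[C@@](C)(C(=O)OC)[C@@H]2[C@@H](O)C[C@@]1(C)O)[C@H]1C[C@@H]2OC(O)C[C@@]2(C)OO1 | intermediate (not isolated)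
35 | CNP0162504.1 | C=C(CC[C@@H]1[C@@]2(C)CCC[C@@](C)(C(=O)OC)[C@@H]2[C@@H](O)C[C@@]1(C)O)[C@H]1C[C@@H]2OC(=O)C[C@@]2(C)OO1 | target

Total step count: 23. Longest linear sequence: 20 steps (steps 1–12, then 16–23); the side-chain aldehyde 24 is made in 3 steps (13–15).

Steps most likely to fail

Step 21. What may go wrong: ionisation of the allylic mesylate, or its attack by H2O2, during the acidic perhydrolysis before the tertiary hydroperoxide is in place; or base-induced fragmentation of the β-hydroxy hydroperoxide instead of ring closure. The fallback replaces the sulfonate by a leaving group that tolerates acid and peroxide and reaches the same centre by double inversion. It sets out from enone 26: reduction with (S)-Me-CBS oxazaborolidine and catecholborane should give the (1′R)-allylic alcohol F1. Shi epoxidation as in step 19 then gives the (1′R,3′S,4′S)-epoxy alcohol F2. Appel chlorination (PPh3, CCl4, 2,6-lutidine) with inversion gives the (1′S)-allylic chloride F3. Perhydrolysis with H2O2 and H3PMo12O40 gives the hydroperoxy chloride F4, and Cs2CO3 in MeCN closes the ring with a second inversion, coming back to the route at 31.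

Step 9. What may go wrong: loss of site selectivity or over-oxidation in the iron-catalysed C–H oxidation (attack at the tertiary C5–H or C9–H bonds or on the tether). The fallback uses a radical relay from oxygen and sets out from 10. MeOH with PPTS and trimethyl orthoformate should give the cyclic methyl ketal F5, which masks the C8 hydroxyl and the ketone together. The hypoiodite reaction of the free C18 alcohol (PhI(OAc)2, I2, visible light, cyclohexane) then transfers H6α to the alkoxy radical (1,5-hydrogen shift) and closes the 6α,18-ether F6. RuCl3 (cat.) with NaIO4 oxidises the ether CH2 to the lactone ketal F7, and 1 M HCl in THF removes the ketal, coming back to the route at 13.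

Step 4. What may go wrong: termination of the cascade by proton loss from the C8 cation while the ketone is held by aluminium, so that oxygen capture does not occur. The fallback separates carbocyclisation from oxygen capture and sets out from 4. Cyclisation with SnCl4 in CH2Cl2 at −78 °C is taken on purpose to the alkene-terminated bicyclic 3β-hydroxy 8(17)-ene ketone F8 (its 7-ene isomer behaves alike). Catalytic p-TsOH in CH2Cl2 then reprotonates the alkene to the C8 cation, which the ketone oxygen traps under thermodynamic control on the equatorial side, coming back to the route at 5.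

Further compounds
F1 | step 21 | (1′R)-allylic alcohol, C1′ epimer of 27 | C=C(CC[C@@H]1[C@@]2(C)CCC[C@@](C)(C(=O)OC)[C@@H]2[C@@H](O[Si](CC)(CC)CC)C[C@@]1(C)O[Si](CC)(CC)CC)[C@H](O)C/C=C(\C)CCO[Si](c1ccccc1)(c1ccccc1)C(C)(C)C
F2 | step 21 | (1′R,3′S,4′S)-epoxy alcohol, C1′ epimer of 28 | C=C(CC[C@@H]1[C@@]2(C)CCC[C@@](C)(C(=O)OC)[C@@H]2[C@@H](O[Si](CC)(CC)CC)C[C@@]1(C)O[Si](CC)(CC)CC)[C@H](O)C[C@@H]1O[C@@]1(C)CCO[Si](c1ccccc1)(c1ccccc1)C(C)(C)C
F3 | step 21 | (1′S,3′S,4′S)-epoxy allylic chloride | C=C(CC[C@@H]1[C@@]2(C)CCC[C@@](C)(C(=O)OC)[C@@H]2[C@@H](O[Si](CC)(CC)CC)C[C@@]1(C)O[Si](CC)(CC)CC)[C@@H](Cl)C[C@@H]1O[C@@]1(C)CCO[Si](c1ccccc1)(c1ccccc1)C(C)(C)C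
F4 | step 21 | (1′S,3′S,4′R)-1′-chloro-4′-hydroperoxy-3′-hydroxy compound | C=C(CC[C@@H]1[C@@]2(C)CCC[C@@](C)(C(=O)OC)[C@@H]2[C@@H](O[Si](CC)(CC)CC)C[C@@]1(C)O[Si](CC)(CC)CC)[C@@H](Cl)C[C@H](O)[C@](C)(OO)CCO[Si](c1ccccc1)(c1ccccc1)C(C)(C)C
F5 | step 9 | 13-methoxy-8α,13-epoxy-14,15-dinorlabdan-18-ol | COC1(C)CC[C@@H]2[C@@]3(C)CCC[C@@](C)(CO)[C@@H]3CC[C@@]2(C)O1
F6 | step 9 | 13-methoxy-6α,18:8α,13-diepoxy-14,15-dinorlabdane | COC1(C)CC[C@@H]2[C@@]3(C)CCC[C@@](C)(CO4)[C@@H]3[C@@H]4C[C@@]2(C)O1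
F7 | step 9 | 13-methoxy-8α,13-epoxy-14,15-dinorlabdan-18,6α-olide | COC1(C)CC[C@@H]2[C@@]3(C)CCC[C@@](C)(C(=O)O4)[C@@H]3[C@@H]4C[C@@]2(C)O1
F8 | step 4 | 18-(tert-butyldiphenylsilyloxy)-3β-hydroxy-14,15-dinorlabd-8(17)-en-13-one | CC(=O)CC[C@@H]1[C@@]2(C)CC[C@H](O)[C@@](C)(CO[Si](c3ccccc3)(c3ccccc3)C(C)(C)C)[C@@H]2CCC1=C
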